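Readings and results were computed with made-up constants; noise was put on by code.

An easy step comes first: each turn at the catalyst spends one reagent and makes one product, and each homo dimer spends two reagent. What counts is therefore the fraction of reagent left for product.

| setting | alder | larch | south-east | north-east | north |
|---|---|---|---|---|---|
| left-handed substrate | 0.050 M | 0.075 M | 0.10 M | 0.10 M | 0.10 M |
| right-handed substrate | 0.050 M | 0.075 M | 0.10 M | 0.10 M | 0.10 M |
| reagent | 0.060 M | 0.060 M | 0.0600 M | 0.0600 M | 0.0600 M |
| catalyst | 10 mM | 10 mM | 10 mM | 10 mM | 10 mM |
| temperature | −25 °C | 5 °C | 5 °C | 30 °C | −20 °C |
| remark | run made earlier | run made earlier |  |  |  |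
| time |  |  | 2.0 min | 2.0 min | 2.0 min |

alder run (percent of the left-handed substrate and right-handed substrate together charged)

| time / min | left-handed product / % | left-handed substrate / % |
|---|---|---|
| 1.00 | 15.4 | 30.2 |
| 2.00 | 19.0 | 25.1 |
| 4.00 | 21.6 | 20.1 |
| 6.00 | 21.9 | 20.2 |
| 8.00 | 21.3 | 19.4 |

larch run (percent of the left-handed substrate and right-handed substrate together charged)

| time / s | left-handed product / % | left-handed substrate / % |
|---|---|---|
| 15.0 | 14.1 | 30.3 |
| 30.0 | 15.5 | 28.3 |
| 50.0 | 16.6 | 28.3 |
| 60.0 | 16.0 | 28.8 |
| 80.0 | 16.3 | 27.3 |
| 90.0 | 16.9 | 28.5 |
| 120 | 16.1 | 27.6 |

(readings scatter by 0.5 percentage points)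

- catalyst is single-handed; left-handed substrate and right-handed substrate are mirror images of each other, charged as a racemate, each of them at the stated concentration
- the numbers in the tables scatter with a standard deviation of 0.5 percentage points
- reactions considered so far: reagent + catalyst + left-handed substrate -> catalyst + left-handed product; reagent + catalyst + right-handed substrate -> catalyst + right-handed product; 2 reagent -> homo dimer; left-handed product <-> right-handed product

* which flask leads in amount of left-handed product, in percent of the left-handed substrate and right-handed substrate together charged ("all alike" within 1.5 percentage points) (south-east / north-east / north / all alike)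
* how much left-handed product is there at the end, in percent of the left-handed substrate and right-handed substrate together charged: south-east
* how much left-handed product is there at the end, in percent of the left-handed substrate and right-handed substrate together charged: north-east
* how much left-handed product is there at the end, in percent of the left-handed substrate and right-handed substrate together charged: north

Reagent is the limiting reagent here: the readings of alder and larch go flat with left-handed substrate still at 19.4% and 27.6%. In larch, left-handed product reads 16.1%, less than the 22 percentage points of left-handed substrate lost, so my reckoning takes left-handed product as half of the product, a racemate. The flat readings then put the share of reagent lost to homo dimer at 28.0% in alder and 18.1% in larch.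

By the rate laws, homo dimer formation over catalysed turnover goes as [reagent]/([catalyst][substrate]). At fixed [reagent] and [catalyst], lost share times charged [left-handed substrate] should hold steady. It reads 0.0140 M in alder at −25 °C and 0.0136 M in larch at 5 °C, so between these two runs temperature hardly shows. Their mean, 0.0138 M, is the loss level: lost share times charged [left-handed substrate].

Two extremes frame my reckoning for the new flasks, with the product taken as a racemate in both. With no homo dimer, left-handed product comes to 15.0%; with the lost share of larch unchanged, to 12.3%. At fixed [reagent] and [catalyst] the rule above lowers the lost share as the substrate charge rises, so my reckoning places the new flasks between these two figures. The loss level gives a lost share of 13.8% and left-handed product of 12.9%, and my reckoning uses that one figure at each temperature.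

The forecast says all alike, with 13% (12% to 14%) in south-east, 12.8% (11.3% to 14.2%) in north-east and 13.1% (11.6% to 14.2%) in north: “This suggests fast product racemisation”.

The simulation gives all alike: 12.6% in south-east, 12.5% in north-east, 12.7% in north.

    reagent + catalyst + left-handed substrate → catalyst + left-handed product (k = 33.7 /M²/s, Ea = 37.0 kJ/mol)
    reagent + catalyst + right-handed substrate → catalyst + right-handed product (k = 11.5 /M²/s, Ea = 40.0 kJ/mol)
    2 reagent → homo dimer (k = 0.121 /M/s, Ea = 40.0 kJ/mol)
    left-handed product ⇌ right-handed product (k = 0.0273 /s, Ea = 61.0 kJ/mol)
    (constants at −20 °C)

In north, the half-life of left-handed product by the forward step alone at 0.236 min, 0.42 min, is short against the time 2.0 min. Left-handed and right-handed product stand there at 12.7% and 12.5% after 2.00 min. In south-east, homo dimer at 0.00472 M took 15.7% of the reagent, a loss level of 0.0157 M against 0.0138 M. Scaled to 0.040 M of catalyst, the loss level becomes 0.00345 M, which gives 14.5%; the neighbour of north with that catalyst gives 14.4%.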